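A direct plan would grow the chain from the ring A end: Brown allylboration of aldehyde A1 would set C3 in homoallylic alcohol A2.
A tert-butyl carbonate and IBr would relay this centre to C5 through iodocarbonate A3, and base would give epoxy alcohol A4.
The benzylic Grignard reagent A5 under copper catalysis would then add C7 with ring B, before acetylation and hydrogenolysis.
Weakest points:
(a) The relay from C3 to C5 (carbonate, iodocyclisation, epoxide closure) would spend three operations that form no C–C bond, would rest on 1,3-induction that needs about −85 °C, and would expose an electron-rich dialkoxyarene to IBr.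
(b) The epoxide opening by the electron-rich benzylic Grignard reagent would be the only point of convergence, late in the sequence, and would suffer from Wurtz coupling when the reagent is made and from the free hydroxyl group that consumes it.
(c) The plan would be linear throughout: the two stereocentres would be made one after the other on one chain, the second depending on the first, so every shortfall would surface late as diastereomers of a pseudo-meso compound.

**Retrosynthetic overview**
The target is a pseudo-meso syn-1,3-diol diacetate: C3 and C5 are mirror-image carbinol carbons, each heading a 3-arylpropyl unit (C1–C3 with guaiacyl ring A, C5–C7 with catechol ring B), joined only through the methylene C4.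
Both bonds to C4 are cut: C4 comes from bis(pinacolato)borylmethane, and C3 and C5 are the carbinol carbons of two 3-arylpropan-1-ols, used as α-lithiated triisopropylbenzoates (C6–C3 + C1 + C3–C6, as in the biogenesis of diarylheptanoids).
Two lithiation–borylation homologations insert these carbons into the two C–B bonds of the linchpin, with (−)-sparteine for the ring A half and (+)-sparteine for the ring B half; each stereocentre is set by its own reagent, and both oxygens appear together when the C–B bonds are oxidised.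
No ring is formed (both arenes are bought); the design needs no 1,3-relay, no halocyclisation, no epoxide and no benzylic organometallic, and the halves meet in the middle of a convergent route that ends with acetylation and one fluoride deprotection.

Key step: step 7

Remark: the methyl ester of dihydrocaffeic acid and both enantiomers of sparteine are taken as purchasable; the ester is otherwise one Fischer esterification away from the acid.

**Step 1**
Reactants: 1 dihydroconiferyl alcohol [3-(4-hydroxy-3-methoxyphenyl)propan-1-ol]; 2 2,4,6-tri(propan-2-yl)benzoic acid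
Product: 3 3-(4-hydroxy-3-methoxyphenyl)propyl 2,4,6-tri(propan-2-yl)benzoate
Conditions: 2 (1.05 equiv), PPh3, DIAD, THF, 0 °C → rt
Reagents that add atoms: 2,4,6-tri(propan-2-yl)benzoic acid 2, CC(C)c1cc(C(C)C)c(C(=O)O)c(C(C)C)c1
Why: Mitsunobu esterification in which the betaine is protonated by the carboxylic acid, far more acidic than the phenol, so the carboxylate displaces the primary alkoxyphosphonium group and the phenol should stay free; no stereocentre is involved.

**Step 2**
Reactants: 3 3-(4-hydroxy-3-methoxyphenyl)propyl 2,4,6-tri(propan-2-yl)benzoate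
Product: 4 3-{4-[(tert-butyldimethylsilyl)oxy]-3-methoxyphenyl}propyl 2,4,6-tri(propan-2-yl)benzoate
Conditions: TBSCl, imidazole, DMF, rt
Reagents that add atoms: tert-butyldimethylsilyl chloride, CC(C)(C)[Si](C)(C)Cl
Why: Imidazole-promoted silyl ether formation gives an aryl silyl ether that has no acidic ether C–H and should tolerate sBuLi at −78 °C, in contrast to a benzyl ether.

**Step 3**
Reactants: 4 3-{4-[(tert-butyldimethylsilyl)oxy]-3-methoxyphenyl}propyl 2,4,6-tri(propan-2-yl)benzoate; 5 bis(pinacolato)borylmethane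
Product: 8 2,2'-[(2S)-4-{4-[(tert-butyldimethylsilyl)oxy]-3-methoxyphenyl}butane-1,2-diyl]bis(4,4,5,5-tetramethyl-1,3,2-dioxaborolane), via (S)-α-lithio benzoate 6 (not isolated), via lithium boronate complex 7 (not isolated)
Conditions: sBuLi (1.25 equiv), (−)-sparteine (1.3 equiv), Et2O, −78 °C, 5 h; then 5 (1.5 equiv), −78 °C, 2 h; → 35 °C, 12 h; aq. NH4Cl
Reagents that add atoms: bis(pinacolato)borylmethane 5, CC1(C)OB(CB2OC(C)(C)C(C)(C)O2)OC1(C)C
Why: Sparteine-mediated asymmetric deprotonation removes the pro-S hydrogen to give the configurationally stable carbenoid 6, which adds to one boron of 5 with retention, and the 1,2-metallate rearrangement of 7 with inversion at carbon and loss of the benzoate (lithiation–borylation, a Matteson-type homologation) forms C3–C4 and sets the C3–B stereocentre by reagent control, while the bulk of the diamine-bound carbenoid and the excess of 5 should stop the reaction after one homologation.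

**Step 4**
Reactants: 9 methyl 3-(3,4-dihydroxyphenyl)propanoate
Product: 10 methyl 3-{3,4-bis[(tert-butyldimethylsilyl)oxy]phenyl}propanoate
Conditions: TBSCl (2.5 equiv), imidazole, DMF, rt
Reagents that add atoms: tert-butyldimethylsilyl chloride, CC(C)(C)[Si](C)(C)Cl
Why: Silyl ether formation at both catechol oxygens masks the acidic phenols in the same base-tolerant form as in ring A, so that all three phenols can be freed together at the end.

**Step 5**
Reactants: 10 methyl 3-{3,4-bis[(tert-butyldimethylsilyl)oxy]phenyl}propanoate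
Product: 11 3-{3,4-bis[(tert-butyldimethylsilyl)oxy]phenyl}propan-1-ol
Conditions: iBu2AlH (2.5 equiv), CH2Cl2, −78 → 0 °C; aq. potassium sodium tartrate
Reagents that add atoms: none
Why: Hydride reduction of the methyl ester at low temperature should give the primary alcohol and leave the aryl silyl ethers intact.

**Step 6**
Reactants: 11 3-{3,4-bis[(tert-butyldimethylsilyl)oxy]phenyl}propan-1-ol; 2 2,4,6-tri(propan-2-yl)benzoic acid
Product: 12 3-{3,4-bis[(tert-butyldimethylsilyl)oxy]phenyl}propyl 2,4,6-tri(propan-2-yl)benzoate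
Conditions: 2 (1.1 equiv), PPh3, DIAD, THF, 0 °C → rt
Reagents that add atoms: 2,4,6-tri(propan-2-yl)benzoic acid 2, CC(C)c1cc(C(C)C)c(C(=O)O)c(C(C)C)c1
Why: Mitsunobu esterification installs the hindered benzoate, whose carbonyl group directs the later α-deprotonation and which serves as the leaving group in the 1,2-metallate shift.

**Step 7**
Reactants: 12 3-{3,4-bis[(tert-butyldimethylsilyl)oxy]phenyl}propyl 2,4,6-tri(propan-2-yl)benzoate; 8 2,2'-[(2S)-4-{4-[(tert-butyldimethylsilyl)oxy]-3-methoxyphenyl}butane-1,2-diyl]bis(4,4,5,5-tetramethyl-1,3,2-dioxaborolane)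
Product: 16 (3R,5S)-1-{4-[(tert-butyldimethylsilyl)oxy]-3-methoxyphenyl}-7-{3,4-bis[(tert-butyldimethylsilyl)oxy]phenyl}heptane-3,5-diol, via (R)-α-lithio benzoate 13 (not isolated), via lithium boronate complex 14 (not isolated), via syn-1,3-bis(boronic ester) 15 (not isolated)
Conditions: 12 (1.5 equiv), sBuLi (1.4 equiv), (+)-sparteine (1.5 equiv), Et2O, −78 °C, 5 h; then 8 (1.0 equiv), −78 °C, 3 h; → 35 °C, 12 h; aq. NH4Cl; then NaBO3·4H2O, THF/H2O, rt
Reagents that add atoms: bis(boronic ester) 8, COc1cc(CC[C@H](CB2OC(C)(C)C(C)(C)O2)B2OC(C)(C)C(C)(C)O2)ccc1O[Si](C)(C)C(C)(C)C; sodium perborate tetrahydrate NaBO3·4H2O, [Na+].[O-]OB=O.O.O.O.O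
Why: sBuLi and (+)-sparteine remove the pro-R hydrogen of 12 to give the configurationally stable carbenoid 13, which adds with retention to the less hindered, primary boron of 8; in boronate 14 the C4 methylene then migrates to C5 with inversion while the benzoate leaves antiperiplanar, and perborate finally replaces both C–B bonds by C–O bonds with retention. The closest known reaction type is the lithiation–borylation homologation of the primary boron of 1,2-bis(boronic esters) with lithiated primary benzoates, followed by oxidation to 1,3-diols. No ring is closed; the step joins the two halves at C4–C5. C5 is set by the diamine alone and C3 is carried from step 3, so the use of mirror-image diamines for the two mirror-image carbinol carbons should give the syn (3R,5S) diol, and the minor enantiomer of either carbenoid should end up in an anti diastereomer that chromatography of the diol can remove. The step needs selectivity for the primary over the secondary boron, which the arylethyl-flanked secondary site supplies by its bulk, α-lithiation in preference to ring metalation or attack at silicon, which the carbonyl-directed deprotonation at −78 °C and the absence of acidic ether C–H bonds should secure, and survival of the aryl silyl ethers in the oxidation, which is why mild perborate is used.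

**Step 8**
Reactants: 16 (3R,5S)-1-{4-[(tert-butyldimethylsilyl)oxy]-3-methoxyphenyl}-7-{3,4-bis[(tert-butyldimethylsilyl)oxy]phenyl}heptane-3,5-diol
Product: 17 (3R,5S)-1-{4-[(tert-butyldimethylsilyl)oxy]-3-methoxyphenyl}-7-{3,4-bis[(tert-butyldimethylsilyl)oxy]phenyl}heptane-3,5-diyl diacetate
Conditions: Ac2O, pyridine, DMAP (cat.), CH2Cl2, 0 °C → rt
Reagents that add atoms: acetic anhydride, CC(=O)OC(C)=O
Why: DMAP-catalysed O-acetylation of the only two free hydroxyl groups does not touch either stereocentre.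

**Step 9**
Reactants: 17 (3R,5S)-1-{4-[(tert-butyldimethylsilyl)oxy]-3-methoxyphenyl}-7-{3,4-bis[(tert-butyldimethylsilyl)oxy]phenyl}heptane-3,5-diyl diacetate
Product: 18 (3R,5S)-7-(3,4-dihydroxyphenyl)-1-(4-hydroxy-3-methoxyphenyl)heptane-3,5-diyl diacetate (CNP0315129.1)
Conditions: Bu4NF (3.3 equiv), AcOH (3.5 equiv), THF, 0 °C, argon
Reagents that add atoms: none
Why: Fluoride-mediated desilylation of the three aryl silyl ethers, buffered with acetic acid so that no free phenoxide can take over an acetyl group, should leave the secondary acetates and both stereocentres untouched and give the target.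

**Compound list**
1 | dihydroconiferyl alcohol, 3-(4-hydroxy-3-methoxyphenyl)propan-1-ol | COc1cc(CCCO)ccc1O | starting material
2 | 2,4,6-tri(propan-2-yl)benzoic acid | CC(C)c1cc(C(C)C)c(C(=O)O)c(C(C)C)c1 | starting material
3 | 3-(4-hydroxy-3-methoxyphenyl)propyl 2,4,6-tri(propan-2-yl)benzoate | COc1cc(CCCOC(=O)c2c(C(C)C)cc(C(C)C)cc2C(C)C)ccc1O | intermediate
4 | 3-{4-[(tert-butyldimethylsilyl)oxy]-3-methoxyphenyl}propyl 2,4,6-tri(propan-2-yl)benzoate | COc1cc(CCCOC(=O)c2c(C(C)C)cc(C(C)C)cc2C(C)C)ccc1O[Si](C)(C)C(C)(C)C | intermediate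
5 | bis(pinacolato)borylmethane, 2,2'-methylenebis(4,4,5,5-tetramethyl-1,3,2-dioxaborolane) | CC1(C)OB(CB2OC(C)(C)C(C)(C)O2)OC1(C)C | starting material
6 | (1S)-3-{4-[(tert-butyldimethylsilyl)oxy]-3-methoxyphenyl}-1-lithiopropyl 2,4,6-tri(propan-2-yl)benzoate, formed as its (−)-sparteine complex | [Li][C@@H](CCc1ccc(O[Si](C)(C)C(C)(C)C)c(OC)c1)OC(=O)c1c(C(C)C)cc(C(C)C)cc1C(C)C | intermediate
7 | lithium boronate complex of 6 with 5, (S) at the benzoate-bearing carbon | [Li+].CC1(C)O[B-](CB2OC(C)(C)C(C)(C)O2)([C@@H](CCc2ccc(O[Si](C)(C)C(C)(C)C)c(OC)c2)OC(=O)c2c(C(C)C)cc(C(C)C)cc2C(C)C)OC1(C)C | intermediate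
8 | 2,2'-[(2S)-4-{4-[(tert-butyldimethylsilyl)oxy]-3-methoxyphenyl}butane-1,2-diyl]bis(4,4,5,5-tetramethyl-1,3,2-dioxaborolane) | COc1cc(CC[C@H](CB2OC(C)(C)C(C)(C)O2)B2OC(C)(C)C(C)(C)O2)ccc1O[Si](C)(C)C(C)(C)C | intermediate
9 | methyl 3-(3,4-dihydroxyphenyl)propanoate | COC(=O)CCc1ccc(O)c(O)c1 | starting material
10 | methyl 3-{3,4-bis[(tert-butyldimethylsilyl)oxy]phenyl}propanoate | COC(=O)CCc1ccc(O[Si](C)(C)C(C)(C)C)c(O[Si](C)(C)C(C)(C)C)c1 | intermediate
11 | 3-{3,4-bis[(tert-butyldimethylsilyl)oxy]phenyl}propan-1-ol | OCCCc1ccc(O[Si](C)(C)C(C)(C)C)c(O[Si](C)(C)C(C)(C)C)c1 | intermediate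
12 | 3-{3,4-bis[(tert-butyldimethylsilyl)oxy]phenyl}propyl 2,4,6-tri(propan-2-yl)benzoate | CC(C)c1cc(C(C)C)c(C(=O)OCCCc2ccc(O[Si](C)(C)C(C)(C)C)c(O[Si](C)(C)C(C)(C)C)c2)c(C(C)C)c1 | intermediate
13 | (1R)-3-{3,4-bis[(tert-butyldimethylsilyl)oxy]phenyl}-1-lithiopropyl 2,4,6-tri(propan-2-yl)benzoate, formed as its (+)-sparteine complex | [Li][C@H](CCc1ccc(O[Si](C)(C)C(C)(C)C)c(O[Si](C)(C)C(C)(C)C)c1)OC(=O)c1c(C(C)C)cc(C(C)C)cc1C(C)C | intermediate
14 | lithium boronate complex of 13 with the primary boron of 8, (R) at the benzoate-bearing carbon and (S) at the boron-bearing carbon | [Li+].CC1(C)O[B-](C[C@@H](CCc2ccc(O[Si](C)(C)C(C)(C)C)c(OC)c2)B2OC(C)(C)C(C)(C)O2)([C@H](CCc2ccc(O[Si](C)(C)C(C)(C)C)c(O[Si](C)(C)C(C)(C)C)c2)OC(=O)c2c(C(C)C)cc(C(C)C)cc2C(C)C)OC1(C)C | intermediate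
15 | 2,2'-[(3R,5S)-1-{4-[(tert-butyldimethylsilyl)oxy]-3-methoxyphenyl}-7-{3,4-bis[(tert-butyldimethylsilyl)oxy]phenyl}heptane-3,5-diyl]bis(4,4,5,5-tetramethyl-1,3,2-dioxaborolane) | COc1cc(CC[C@H](C[C@H](CCc2ccc(O[Si](C)(C)C(C)(C)C)c(O[Si](C)(C)C(C)(C)C)c2)B2OC(C)(C)C(C)(C)O2)B2OC(C)(C)C(C)(C)O2)ccc1O[Si](C)(C)C(C)(C)C | intermediate
16 | (3R,5S)-1-{4-[(tert-butyldimethylsilyl)oxy]-3-methoxyphenyl}-7-{3,4-bis[(tert-butyldimethylsilyl)oxy]phenyl}heptane-3,5-diol | COc1cc(CC[C@H](C[C@H](CCc2ccc(O[Si](C)(C)C(C)(C)C)c(O[Si](C)(C)C(C)(C)C)c2)O)O)ccc1O[Si](C)(C)C(C)(C)C | intermediate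
17 | (3R,5S)-1-{4-[(tert-butyldimethylsilyl)oxy]-3-methoxyphenyl}-7-{3,4-bis[(tert-butyldimethylsilyl)oxy]phenyl}heptane-3,5-diyl diacetate | COc1cc(CC[C@H](C[C@H](CCc2ccc(O[Si](C)(C)C(C)(C)C)c(O[Si](C)(C)C(C)(C)C)c2)OC(C)=O)OC(C)=O)ccc1O[Si](C)(C)C(C)(C)C | intermediate
18 | (3R,5S)-7-(3,4-dihydroxyphenyl)-1-(4-hydroxy-3-methoxyphenyl)heptane-3,5-diyl diacetate (CNP0315129.1) | COc1cc(CC[C@H](C[C@H](CCc2ccc(O)c(O)c2)OC(C)=O)OC(C)=O)ccc1O | target

**Step count and risks**
Total step count: 9. Longest linear sequence: 6 steps (1, 2, 3, 7, 8, 9 or 4, 5, 6, 7, 8, 9).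

Steps most likely to fail:

- **Step 7.** The diamine-bound carbenoid may add slowly and reversibly to the β-branched primary boron of 8, or attack the secondary boron, so that conversion and diastereopurity suffer. The fallback makes the carbenoid by transmetallation instead of deprotonation. It sets out from 12, which is lithiated as before [sBuLi, (+)-sparteine, Et2O, −78 °C] and quenched with Me3SnCl to give (1R)-3-{3,4-bis[(tert-butyldimethylsilyl)oxy]phenyl}-1-(trimethylstannyl)propyl 2,4,6-tri(propan-2-yl)benzoate F1, which is purified. Tin–lithium exchange with nBuLi (Et2O, −78 °C) then gives the same carbenoid free of diamine, the smaller form that is known to homologate hindered boronic esters. Addition of 8, warming and perborate oxidation return to the route at 16.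

- **Step 3.** During the long deprotonation, metalation of the arene or attack of sBuLi at silicon may compete with α-lithiation, and a second homologation of the product may occur. The fallback makes the first C–B stereocentre without any organolithium, by catalytic enantioselective diboration. It sets out from 1: bis-silylation (TBSCl, imidazole, DMF) gives tert-butyl{2-methoxy-4-[3-((tert-butyldimethylsilyl)oxy)propyl]phenoxy}dimethylsilane F2, and mild acid (PPTS, MeOH) frees only the primary alcohol to give 3-{4-[(tert-butyldimethylsilyl)oxy]-3-methoxyphenyl}propan-1-ol F3. Dess–Martin oxidation gives 3-{4-[(tert-butyldimethylsilyl)oxy]-3-methoxyphenyl}propanal F4, and Wittig methylenation (Ph3P=CH2, THF) gives 4-(but-3-en-1-yl)-1-[(tert-butyldimethylsilyl)oxy]-2-methoxybenzene F5. Diboration with B2pin2, Pt(dba)3 and a TADDOL-derived phenylphosphonite, in the ligand enantiomer that delivers the (S)-configured product, returns to the route at 8.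

- **Step 9.** Phenoxides formed by fluoride may take over acetyl groups from the secondary acetates, and the freed catechol may be oxidised by air. The fallback moves the desilylation in front of the acylation. It sets out from 16: Bu4NF (THF, 0 °C) gives (3R,5S)-7-(3,4-dihydroxyphenyl)-1-(4-hydroxy-3-methoxyphenyl)heptane-3,5-diol F6, and exhaustive acetylation (Ac2O, pyridine, DMAP) gives the pentaacetate (3R,5S)-1-(4-acetoxy-3-methoxyphenyl)-7-(3,4-diacetoxyphenyl)heptane-3,5-diyl diacetate F7. Chemoselective aminolysis of the three aryl acetates with pyrrolidine (MeCN, 0 °C), which should spare secondary alkyl acetates, returns to the route at 18.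

**Further compounds**
F1 | step 7 | (1R)-3-{3,4-bis[(tert-butyldimethylsilyl)oxy]phenyl}-1-(trimethylstannyl)propyl 2,4,6-tri(propan-2-yl)benzoate | C[Sn](C)(C)[C@H](CCc1ccc(O[Si](C)(C)C(C)(C)C)c(O[Si](C)(C)C(C)(C)C)c1)OC(=O)c1c(C(C)C)cc(C(C)C)cc1C(C)C
F2 | step 3 | tert-butyl{2-methoxy-4-[3-((tert-butyldimethylsilyl)oxy)propyl]phenoxy}dimethylsilane | COc1cc(CCCO[Si](C)(C)C(C)(C)C)ccc1O[Si](C)(C)C(C)(C)C
F3 | step 3 | 3-{4-[(tert-butyldimethylsilyl)oxy]-3-methoxyphenyl}propan-1-ol | COc1cc(CCCO)ccc1O[Si](C)(C)C(C)(C)C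
F4 | step 3 | 3-{4-[(tert-butyldimethylsilyl)oxy]-3-methoxyphenyl}propanal | COc1cc(CCC=O)ccc1O[Si](C)(C)C(C)(C)C
F5 | step 3 | 4-(but-3-en-1-yl)-1-[(tert-butyldimethylsilyl)oxy]-2-methoxybenzene | COc1cc(CCC=C)ccc1O[Si](C)(C)C(C)(C)C
F6 | step 9 | (3R,5S)-7-(3,4-dihydroxyphenyl)-1-(4-hydroxy-3-methoxyphenyl)heptane-3,5-diol | COc1cc(CC[C@H](C[C@H](CCc2ccc(O)c(O)c2)O)O)ccc1O
F7 | step 9 | (3R,5S)-1-(4-acetoxy-3-methoxyphenyl)-7-(3,4-diacetoxyphenyl)heptane-3,5-diyl diacetate | COc1cc(CC[C@H](C[C@H](CCc2ccc(OC(C)=O)c(OC(C)=O)c2)OC(C)=O)OC(C)=O)ccc1OC(C)=O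
A1 | direct plan | 3-[4-(benzyloxy)-3-methoxyphenyl]propanal | COc1cc(CCC=O)ccc1OCc1ccccc1
A2 | direct plan | (3R)-1-[4-(benzyloxy)-3-methoxyphenyl]hex-5-en-3-ol | COc1cc(CC[C@@H](O)CC=C)ccc1OCc1ccccc1
A3 | direct plan | (4R,6R)-4-{2-[4-(benzyloxy)-3-methoxyphenyl]ethyl}-6-(iodomethyl)-1,3-dioxan-2-one | COc1cc(CC[C@@H]2C[C@H](CI)OC(=O)O2)ccc1OCc1ccccc1
A4 | direct plan | (2R)-4-[4-(benzyloxy)-3-methoxyphenyl]-1-[(2R)-oxiran-2-yl]butan-2-ol | COc1cc(CC[C@@H](O)C[C@@H]2CO2)ccc1OCc1ccccc1
A5 | direct plan | 3,4-bis(benzyloxy)benzylmagnesium chloride | Cl[Mg]Cc1ccc(OCc2ccccc2)c(OCc2ccccc2)c1
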